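**Retrosynthetic overview**
1. Target ⇐ its pentabenzyl ether, by neutral hydrogenolysis as the last step.
2. Pentabenzyl ether ⇐ a free 2'-hydroxychalcone that already carries the finished flavone. Ring C of the dihydroflavonol half is the only ring built and is closed last: C3–O, then O1–C2, by enantioselective epoxidation and 6-endo phenol closure (sets 2R,3R).
3. Chalcone–flavone ⇐ flavone 3'-triflate + 3'-iodochalcone (3'–8'' biaryl bond, one-pot borylation/Suzuki coupling).
4. Flavone 3'-triflate ⇐ luteolin. All three flavone rings are bought ready-made, and the 3'-OH becomes the coupling handle.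
5. 3'-Iodochalcone ⇐ naringenin, opened to the chalcone during benzylation and iodinated next to the freed OH (the future C8).

Assumption: the SMILES defines no axial chirality, so the biaryl axis is left unspecified. Commercial naringenin is used as sold, because step 3 erases its stereocentre.

**Step 1**
Reactants: 1 luteolin
Product: 2 luteolin 7,4'-dibenzyl ether = 7-(benzyloxy)-2-[4-(benzyloxy)-3-hydroxyphenyl]-5-hydroxy-4H-chromen-4-one
Conditions: BnBr (2.1 equiv), K2CO3 (2.2 equiv), DMF, 0 °C to rt, 16 h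
Reagents that add atoms: benzyl bromide, BrCc1ccccc1
Why: Williamson etherification under acidity control, in which the 7-OH and 4'-OH (vinylogous acids conjugated to C4=O) react first, the 3'-OH is less acidic and the 5-OH is locked in a hydrogen bond, the same order that gives 4-O-benzyl ethers from 3,4-dihydroxybenzaldehyde and the 3,7,4'-tribenzyl ether from quercetin.

**Step 2**
Reactants: 2 luteolin 7,4'-dibenzyl ether
Product: 3 flavone 3'-triflate = 2-(benzyloxy)-5-[7-(benzyloxy)-5-hydroxy-4-oxo-4H-chromen-2-yl]phenyl trifluoromethanesulfonate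
Conditions: PhNTf2 (1.1 equiv), K2CO3 (1.5 equiv), DMF, rt, 4 h
Reagents that add atoms: N-phenylbis(trifluoromethanesulfonimide), O=S(=O)(N(c1ccccc1)S(=O)(=O)C(F)(F)F)C(F)(F)F
Why: Aryl triflate formation, in which the mild triflyl donor takes the only unchelated phenoxide (3'-O) and leaves the hydrogen-bonded 5-OH untouched.

**Step 3**
Reactants: 4 naringenin
Product: 5 2'-hydroxy-4,4',6'-tris(benzyloxy)chalcone = (E)-1-[2,4-bis(benzyloxy)-6-hydroxyphenyl]-3-[4-(benzyloxy)phenyl]prop-2-en-1-one
Conditions: BnBr (3.3 equiv), K2CO3 (4 equiv), DMF, 80 °C, 8 h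
Reagents that add atoms: benzyl bromide, BrCc1ccccc1
Why: Williamson etherification coupled to base-induced E1cB ring opening (retro-oxa-Michael), in which one of the two ortho phenoxides of the opened chalcone is benzylated and the other stays chelated to the carbonyl and unreactive, giving the thermodynamic E-enone and erasing the old stereocentre.

**Step 4**
Reactants: 5 2'-hydroxy-4,4',6'-tris(benzyloxy)chalcone
Product: 6 3'-iodochalcone = (E)-1-[4,6-bis(benzyloxy)-2-hydroxy-3-iodophenyl]-3-[4-(benzyloxy)phenyl]prop-2-en-1-one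
Conditions: NIS (1.05 equiv), DMF, 0 °C to rt, dark, 6 h
Reagents that add atoms: N-iodosuccinimide, O=C1CCC(=O)N1I
Why: Electrophilic aromatic iodination of the phloroglucinol ring ortho to the free chelated OH, as in the 6-iodination of 5-hydroxy-7-alkoxyflavones and the 3-iodination of 2-hydroxy-4,6-dialkoxyacetophenones, while the enone and ring B are far less nucleophilic.

**Step 5**
Reactants: 3 flavone 3'-triflate; 6 3'-iodochalcone
Product: 8 chalcone–flavone biaryl = (E)-1-{4,6-bis(benzyloxy)-3-[2-(benzyloxy)-5-(7-benzyloxy-5-hydroxy-4-oxo-4H-chromen-2-yl)phenyl]-2-hydroxyphenyl}-3-[4-(benzyloxy)phenyl]prop-2-en-1-one, via flavone boronate 7 (not isolated)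
Conditions: 3, B2pin2 (1.1 equiv), Pd(dppf)Cl2 (5 mol%), KOAc (3 equiv), 1,4-dioxane, 90 °C, 4 h; then 6 (0.9 equiv), Pd(OAc)2 (5 mol%), SPhos (10 mol%), aq K3PO4 (5 equiv), 80 °C, 12 h; dilute HCl work-up
Reagents that add atoms: bis(pinacolato)diboron, CC1(C)OB(B2OC(C)(C)C(C)(C)O2)OC1(C)C (its boryl group sits in 7 and is lost again in 8)
Why: One-pot Miyaura borylation/Suzuki–Miyaura coupling, in which zerovalent palladium inserts first into the C–OTf bond and later into the C–I bond, the bulky electron-rich SPhos handles the tri-ortho-substituted biaryl, and strong aqueous base holds the substrate as the open chalcone phenoxide.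

**Step 6**
Reactants: 8 chalcone–flavone biaryl
Product: 10 pentabenzyl dihydroflavonol–flavone = (2R,3R)-5,7-bis(benzyloxy)-8-[2-(benzyloxy)-5-(7-benzyloxy-5-hydroxy-4-oxo-4H-chromen-2-yl)phenyl]-2-[4-(benzyloxy)phenyl]-3-hydroxy-2,3-dihydro-4H-chromen-4-one, via epoxychalcone 9 (not isolated)
Conditions: Sc(OTf)3 (10 mol%), ligand L* (11 mol%), 30% aq H2O2 (1.5 equiv), THF, 0 °C to 30 °C, 24 h; recrystallise. L* = 1,1'-(propane-1,3-diyl)bis{2-[(2,6-diisopropylphenyl)carbamoyl]piperidine 1-oxide} made from L- or D-pipecolic acid; the antipode used is the one that gives the (αR,βS)-epoxide on a model chalcone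
Reagents that add atoms: hydrogen peroxide, OO
Why: Proposed new method: an enantioselective Lewis-acid "interrupted Algar–Flynn–Oyamada" oxidative cyclisation, in which the chiral N,N'-dioxide complex of trivalent scandium binds the chalcone through its C=O/2'-OH chelate, lowers the enone LUMO and shields one face, so that H2O2 adds to Cβ and the scandium enolate closes on the O–O bond (Weitz–Scheffer sequence) to give the trans-(αR,βS)-epoxide 9, which sets C3 as R; the same Lewis acid then chelates the epoxy ketone and weakens the benzylic Cβ–O bond (stabilised by the 4-benzyloxyphenyl group), and the 2'-OH attacks Cβ from the rear in a 6-endo opening with inversion, which sets C2 as R, while even an ionised pathway collapses to the diequatorial 2,3-trans ring under control of C3; with no base present, the phenoxide-driven 5-exo attack at Cα (the aurone route of 6'-alkoxychalcones) and over-oxidation to the flavonol are shut off; the closest known reaction types are the N,N'-dioxide–Sc(OTf)3/H2O2 epoxidation of simple chalcones without a free ortho OH, the acid-induced β-cyclisation of preformed racemic 2'-hydroxychalcone epoxides and the racemic basic Algar–Flynn–Oyamada reaction, and these have not been run as one catalytic asymmetric operation on a free 2'-hydroxychalcone.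

**Step 7**
Reactants: 10 pentabenzyl dihydroflavonol–flavone
Product: 11 target = (2R,3R)-8-[5-(5,7-dihydroxy-4-oxo-4H-chromen-2-yl)-2-hydroxyphenyl]-3,5,7-trihydroxy-2-(4-hydroxyphenyl)-2,3-dihydro-4H-chromen-4-one
Conditions: H2 (1 atm), Pd/C (10 wt% Pd), THF–MeOH 1:1, rt, stopped at full debenzylation (about 3 h)
Reagents that add atoms: none
Why: Catalytic hydrogenolysis of five aryl benzyl ethers under neutral conditions, which is faster than reduction of the flavone C2=C3 bond or of the chelated ketone and gives no pathway for epimerisation at C2 or C3.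

**Compound list**
1 | luteolin | O=c1cc(-c2ccc(O)c(O)c2)oc2cc(O)cc(O)c12 | starting material
2 | luteolin 7,4'-dibenzyl ether | O=c1cc(-c2ccc(OCc3ccccc3)c(O)c2)oc2cc(OCc3ccccc3)cc(O)c12 | intermediate
3 | flavone 3'-triflate | O=c1cc(-c2ccc(OCc3ccccc3)c(OS(=O)(=O)C(F)(F)F)c2)oc2cc(OCc3ccccc3)cc(O)c12 | intermediate
4 | naringenin | O=C1CC(c2ccc(O)cc2)Oc2cc(O)cc(O)c12 | starting material
5 | 2'-hydroxy-4,4',6'-tris(benzyloxy)chalcone | O=C(/C=C/c1ccc(OCc2ccccc2)cc1)c1c(O)cc(OCc2ccccc2)cc1OCc1ccccc1 | intermediate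
6 | 3'-iodochalcone | O=C(/C=C/c1ccc(OCc2ccccc2)cc1)c1c(O)c(I)c(OCc2ccccc2)cc1OCc1ccccc1 | intermediate
7 | flavone 3'-pinacol boronate (not isolated) | O=c1cc(-c2ccc(OCc3ccccc3)c(B3OC(C)(C)C(C)(C)O3)c2)oc2cc(OCc3ccccc3)cc(O)c12 | intermediate
8 | chalcone–flavone biaryl | O=C(/C=C/c1ccc(OCc2ccccc2)cc1)c1c(O)c(-c2cc(-c3cc(=O)c4c(O)cc(OCc5ccccc5)cc4o3)ccc2OCc2ccccc2)c(OCc2ccccc2)cc1OCc1ccccc1 | intermediate
9 | (αR,βS)-epoxychalcone, oxirane (2R,3S) (not isolated) | O=C([C@@H]1O[C@H]1c1ccc(OCc2ccccc2)cc1)c1c(O)c(-c2cc(-c3cc(=O)c4c(O)cc(OCc5ccccc5)cc4o3)ccc2OCc2ccccc2)c(OCc2ccccc2)cc1OCc1ccccc1 | intermediate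
10 | (2R,3R)-pentabenzyl dihydroflavonol–flavone | O=C1c2c(OCc3ccccc3)cc(OCc3ccccc3)c(-c3cc(-c4cc(=O)c5c(O)cc(OCc6ccccc6)cc5o4)ccc3OCc3ccccc3)c2O[C@H](c2ccc(OCc3ccccc3)cc2)[C@H]1O | intermediate
11 | CNP0374521.1, (2R,3R) | O=C1c2c(O)cc(O)c(-c3cc(-c4cc(=O)c5c(O)cc(O)cc5o4)ccc3O)c2O[C@H](c2ccc(O)cc2)[C@H]1O | target

**Totals**
- Total steps: 7.
- Longest linear sequence: 5 (steps 1, 2, 5, 6, 7 or steps 3, 4, 5, 6, 7).

**Three steps most likely to fail**

Step 4 (site of iodination). Attack at C5', or double iodination, would lead to the wrong 6-linked isomer. The fallback sets out from 5 and comes back at 6. Chalcone 5 is closed by oxa-Michael addition (NaOAc, EtOH, reflux) to racemic 5,7,4'-tris(benzyloxy)flavanone F1. All phenols in it are capped, so NIS in DMF attacks the less hindered C8, as is known for 5,7-dialkoxyflavonoids, and gives racemic 8-iodoflavanone F2. KOH in EtOH–THF at rt then reopens ring C (E1cB) and delivers 6, with the iodine necessarily next to the freed OH.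

Step 5 (hindered coupling on a free-OH enone). The ortho-phenoxide slows oxidative addition, and deiodination or flavanone/chalcone scrambling can occur. The fallback sets out from 3 and comes back at 8. It makes the biaryl bond before the enone exists.
- Bought 2,4,6-trihydroxyacetophenone is dibenzylated (BnBr, K2CO3, DMF) to 1-[2,4-bis(benzyloxy)-6-hydroxyphenyl]ethanone F3.
- F3 is iodinated (NIS, DMF) to 1-[4,6-bis(benzyloxy)-2-hydroxy-3-iodophenyl]ethanone F4.
- Triflate 3 is borylated as before to 7 and coupled with F4 (Pd(PPh3)4, aq K2CO3, DMF, 90 °C), the partner type used in classical biflavone syntheses. This gives the biaryl acetophenone F5.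
- Claisen–Schmidt condensation of F5 with bought 4-(benzyloxy)benzaldehyde (KOH, EtOH–THF, rt) gives 8. The flavone is shielded from hydroxide as its 5-phenoxide.

Step 6 (the proposed new step). The failure modes are Lewis-acid oxa-Michael closure to the flavanone, capture of scandium by the 5-hydroxy-4-pyrone unit, hydrolysis of 9, and low ee. The fallback uses known chemistry, sets out from 8 and comes back at 10.
- NaH and MOMCl in DMF at 0 °C cap both chelated phenols and give the bis(methoxymethyl) ether F6.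
- Juliá–Colonna epoxidation (poly-L-leucine, urea–H2O2, DBU, THF, rt) gives the (αR,βS)-epoxide F7.
- HCl in MeOH–THF at 45 °C removes both methoxymethyl groups. The freed 2'-OH opens the epoxide at the benzylic carbon to give the 2,3-trans product 10, which is recrystallised to raise the ee.

**Further compounds**
F1 | step 4 | racemic 5,7-bis(benzyloxy)-2-[4-(benzyloxy)phenyl]-2,3-dihydro-4H-chromen-4-one | O=C1CC(c2ccc(OCc3ccccc3)cc2)Oc2cc(OCc3ccccc3)cc(OCc3ccccc3)c12
F2 | step 4 | racemic 5,7-bis(benzyloxy)-2-[4-(benzyloxy)phenyl]-8-iodo-2,3-dihydro-4H-chromen-4-one | O=C1CC(c2ccc(OCc3ccccc3)cc2)Oc2c(I)c(OCc3ccccc3)cc(OCc3ccccc3)c12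
F3 | step 5 | 1-[2,4-bis(benzyloxy)-6-hydroxyphenyl]ethanone | CC(=O)c1c(O)cc(OCc2ccccc2)cc1OCc1ccccc1
F4 | step 5 | 1-[4,6-bis(benzyloxy)-2-hydroxy-3-iodophenyl]ethanone | CC(=O)c1c(O)c(I)c(OCc2ccccc2)cc1OCc1ccccc1
F5 | step 5 | 2-[3-(3-acetyl-4,6-bis(benzyloxy)-2-hydroxyphenyl)-4-(benzyloxy)phenyl]-7-(benzyloxy)-5-hydroxy-4H-chromen-4-one | CC(=O)c1c(O)c(-c2cc(-c3cc(=O)c4c(O)cc(OCc5ccccc5)cc4o3)ccc2OCc2ccccc2)c(OCc2ccccc2)cc1OCc1ccccc1
F6 | step 6 | bis(methoxymethyl) ether of 8 (2'-O and flavone 5-O) | O=C(/C=C/c1ccc(OCc2ccccc2)cc1)c1c(OCOC)c(-c2cc(-c3cc(=O)c4c(OCOC)cc(OCc5ccccc5)cc4o3)ccc2OCc2ccccc2)c(OCc2ccccc2)cc1OCc1ccccc1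
F7 | step 6 | (αR,βS)-epoxide of F6, oxirane (2R,3S) | O=C([C@@H]1O[C@H]1c1ccc(OCc2ccccc2)cc1)c1c(OCOC)c(-c2cc(-c3cc(=O)c4c(OCOC)cc(OCc5ccccc5)cc4o3)ccc2OCc2ccccc2)c(OCc2ccccc2)cc1OCc1ccccc1
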